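I began from the end of the run, where 10.0% of the electrophile has to be left in the flask.

electrophile 1.2 M; gas 59 mM (held); time 4.0 d

    electrophile + acid set free → side product (k1 = 0.0110 M⁻¹ h⁻¹)
    electrophile + nucleophile → acid set free + target (k2 = 0.0338 M⁻¹ h⁻¹)
    acid set free + free base ⇌ salt of the base, settled at all times (K3 = 7.8 × 10⁵ M⁻¹)
    gas ⇌ free base, rate k4*(csat - [free base]) (k4 = 0.182 h⁻¹, csat = 59 mM)
    nucleophile + acid set free ⇌ protonated nucleophile, settled at all times (K5 = 17 M⁻¹)
    2 free base → self-condensation product (k6 = 4.02 M⁻¹ h⁻¹)

* the concentration of nucleophile at which the part of the electrophile that has reacted at 4.0 d is just 90%, in M

- two of one species on the left: rate k times its square, two consumed each time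
- at the start none of free base is dissolved
- the amount of nucleophile is what is sought; it is there from the start
- run time (flask): 4.0 d

What mean nucleophile did that end need? With nucleophile replaced by its mean, the electrophile falls pseudo-first-order, so I took the needed mean nucleophile, the logarithm of the wanted fall over the target step's rate constant times the run time: 0.710 M. I set aside the step of electrophile with acid set free, because at that mean nucleophile, protonated nucleophile outnumbers the acid set free by 12.1 to one.

What must the charge add? An even logarithmic fall leaves a mean of 0.469 M electrophile, so a mean of 0.731 M target. Each target uses one nucleophile, and its acid protonates another unless free base takes it. The 1.08 M of acid set free over the run is more than the 1.03 M the gas can bring at full rate, so I took uptake at full rate, a mean of 0.515 M. I therefore reckoned a mean loss of 0.946 M and a charge of 1.66 M. Nucleophile starts above its mean, so I expected the electrophile to fall earlier than in the even fall, with a higher mean loss and a somewhat larger charge.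

The forecast gave 1.65 M, reasoning that “each target formed costs roughly two nucleophiles until the base catches up”.

The simulation gave 1.76 M, so the charge stood 1.05 M above my needed mean, against my reckoned loss of 0.946 M. Target formation was half done by 0.606 d, gas uptake by 2.00 d, and at 1.00 d 56.9% of the electrophile was used, where my even fall has 43.8%. In the flask with half the nucleophile, 62.8% of the electrophile had reacted at the end of the run, which by the same rule means a mean nucleophile of 0.305 M.

The rate constants were drawn at random within sensible limits.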